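**Retrosynthetic overview**

- Feature: the C4–C4a bond joins the C4 carbonyl to ring A, a 5,7-dioxygenated benzene ring whose two carbons ortho to O1 are equivalent before closure. C3 carries two one-carbon arms (C2 and C4), so it maps onto the central carbon of a prochiral 2-aryl-propane-1,3-diol.
- Disconnections: 5-OH ⇒ 5-OMe (19); C4–C4a ⇒ (S)-3-aryloxy-2-arylpropanoic acid 17 by intramolecular Friedel–Crafts acylation; C2–O1 ether ⇒ 3,5-dimethoxyphenol 13 + (S)-monoacetate 12 (Mitsunobu).
- 12 ⇒ diol 11 (lipase desymmetrisation) ⇒ arylmalonate 10 ⇒ bromochromene 8 + diethyl malonate 9.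
- Ring order: the dimethylpyran ring fused to ring B is made first (steps 1–4); ring A arrives intact in 13; the pyranone ring C is closed in step 11; step 12 only frees the 5-hydroxyl.

Key step: step 11

Assumption: Burkholderia cepacia lipase is taken to acetylate the enantiotopic hydroxymethyl arm of diol 11 that gives the (S)-monoacetate 12; the sense has to be confirmed on this ortho-methoxyaryl diol, and the fallback for step 7 covers the opposite outcome.

**Route**

Step 1
Reactants: 1 resorcinol; 2 3-methylbut-2-enoic acid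
Product: 4 7-hydroxy-2,2-dimethylchroman-4-one, via 1-(2,4-dihydroxyphenyl)-3-methylbut-2-en-1-one 3 (not isolated)
Conditions: MeSO3H, P2O5, 70 °C
Reagents that add atoms: none
Why: Friedel–Crafts acylation of resorcinol at C4 by the activated acid gives the ortho-hydroxyaryl enone, which closes by intramolecular oxa-Michael addition; this medium is known to favour the 2,2-dimethylchroman-4-one over the isomeric dihydrocoumarin.

Step 2
Reactants: 4 7-hydroxy-2,2-dimethylchroman-4-one
Product: 5 7-methoxy-2,2-dimethylchroman-4-one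
Conditions: MeI, K2CO3, acetone, reflux
Reagents that add atoms: iodomethane, CI
Why: Williamson O-methylation of the only phenol, which is acidified by the para carbonyl group.

Step 3
Reactants: 5 7-methoxy-2,2-dimethylchroman-4-one
Product: 6 6-bromo-7-methoxy-2,2-dimethylchroman-4-one
Conditions: NBS, MeCN, 0 °C to rt
Reagents that add atoms: N-bromosuccinimide, O=C1CCC(=O)N1Br
Why: Electrophilic aromatic bromination should go to C6, which is para to O1, ortho to the 7-methoxy group and unhindered (C8 lies between two oxygens), and NBS in a polar solvent without acid or initiator should spare the ketone α-position.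

Step 4
Reactants: 6 6-bromo-7-methoxy-2,2-dimethylchroman-4-one
Product: 8 6-bromo-7-methoxy-2,2-dimethyl-2H-chromene, via 6-bromo-7-methoxy-2,2-dimethylchroman-4-ol 7 (not isolated)
Conditions: NaBH4, MeOH, 0 °C to rt; then p-TsOH·H2O (cat.), toluene, 80 °C
Reagents that add atoms: none
Why: Borohydride reduction of the aryl ketone and acid-catalysed E1 dehydration of the benzylic alcohol, whose cation is stabilised by the para 7-methoxy group, should give the 3,4-double bond; the bromine is already in place, so no electrophilic halogen has to meet the chromene alkene.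

Step 5
Reactants: 8 6-bromo-7-methoxy-2,2-dimethyl-2H-chromene; 9 diethyl malonate
Product: 10 diethyl 2-(7-methoxy-2,2-dimethyl-2H-chromen-6-yl)malonate
Conditions: Pd(dba)2 (cat.), P(t-Bu)3·HBF4 (cat.), K3PO4, toluene, 70 °C
Reagents that add atoms: none
Why: Palladium-catalysed α-arylation of a malonate enolate (Buchwald–Hartwig-type coupling): the electron-rich, bulky phosphine allows oxidative addition of the ortho-substituted, electron-rich aryl bromide to zerovalent palladium, and the hindered product resists a second arylation.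

Step 6
Reactants: 10 diethyl 2-(7-methoxy-2,2-dimethyl-2H-chromen-6-yl)malonate
Product: 11 2-(7-methoxy-2,2-dimethyl-2H-chromen-6-yl)propane-1,3-diol
Conditions: LiAlH4, THF, 0 °C to rt (inverse addition); then H2O, aq. NaOH
Reagents that add atoms: none
Why: Hydride reduction of both esters to primary alcohols; adding the malonate to excess LiAlH4 in the cold limits enolisation of the acidic arylmalonate, and the chromene and aryl ethers are inert to hydride.

Step 7
Reactants: 11 2-(7-methoxy-2,2-dimethyl-2H-chromen-6-yl)propane-1,3-diol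
Product: 12 (2S)-3-hydroxy-2-(7-methoxy-2,2-dimethyl-2H-chromen-6-yl)propyl acetate
Conditions: Burkholderia cepacia lipase (immobilised), vinyl acetate, t-BuOMe, 25 °C
Reagents that add atoms: vinyl acetate, C=COC(C)=O
Why: Enzymatic desymmetrisation by irreversible lipase transesterification: the enzyme acylates one enantiotopic hydroxymethyl arm of the prochiral diol, which turns the central carbon into the stereocentre that becomes C3, and tautomerisation of the released vinyl alcohol to acetaldehyde prevents the back reaction.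

Step 8
Reactants: 12 (2S)-3-hydroxy-2-(7-methoxy-2,2-dimethyl-2H-chromen-6-yl)propyl acetate; 13 3,5-dimethoxyphenol
Product: 14 (2S)-3-(3,5-dimethoxyphenoxy)-2-(7-methoxy-2,2-dimethyl-2H-chromen-6-yl)propyl acetate
Conditions: PPh3, DIAD, THF, 0 °C to rt
Reagents that add atoms: none
Why: Mitsunobu etherification: the free primary hydroxyl is activated as its alkoxyphosphonium ion and displaced by the phenoxide in an SN2 reaction at CH2, so the stereocentre is not touched, and the near-neutral medium should avoid 1,3-acetyl migration that would scramble the two arms.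

Step 9
Reactants: 14 (2S)-3-(3,5-dimethoxyphenoxy)-2-(7-methoxy-2,2-dimethyl-2H-chromen-6-yl)propyl acetate
Product: 15 (2R)-3-(3,5-dimethoxyphenoxy)-2-(7-methoxy-2,2-dimethyl-2H-chromen-6-yl)propan-1-ol
Conditions: K2CO3 (cat.), MeOH, 0 °C
Reagents that add atoms: none
Why: Base-catalysed transesterification to methanol removes the acetate without touching the aryl ethers; the descriptor changes to R only through the CIP priorities, not through any change in space.

Step 10
Reactants: 15 (2R)-3-(3,5-dimethoxyphenoxy)-2-(7-methoxy-2,2-dimethyl-2H-chromen-6-yl)propan-1-ol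
Product: 17 (2S)-3-(3,5-dimethoxyphenoxy)-2-(7-methoxy-2,2-dimethyl-2H-chromen-6-yl)propanoic acid, via (2S)-3-(3,5-dimethoxyphenoxy)-2-(7-methoxy-2,2-dimethyl-2H-chromen-6-yl)propanal 16 (not isolated)
Conditions: TEMPO (cat.), PhI(OAc)2, MeCN/H2O, 0 °C to rt
Reagents that add atoms: water, O
Why: Oxoammonium-catalysed oxidation (TEMPO with a hypervalent iodine co-oxidant) takes the primary alcohol to the aldehyde, whose hydrate is oxidised on to the acid in the aqueous medium; the base-free, chlorine-free, weakly acidic conditions should preserve the α-aryl stereocentre and spare the electron-rich rings and the chromene.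

Step 11
Reactants: 17 (2S)-3-(3,5-dimethoxyphenoxy)-2-(7-methoxy-2,2-dimethyl-2H-chromen-6-yl)propanoic acid
Product: 19 (3S)-5,7-dimethoxy-3-(7-methoxy-2,2-dimethyl-2H-chromen-6-yl)chroman-4-one, via (2S)-3-(3,5-dimethoxyphenoxy)-2-(7-methoxy-2,2-dimethyl-2H-chromen-6-yl)propanoyl chloride 18 (not isolated)
Conditions: 1-chloro-N,N,2-trimethylprop-1-en-1-amine, CH2Cl2, 0 °C; then SnCl4, CH2Cl2 (high dilution), −78 to −40 °C; cold aq. NaHCO3
Reagents that add atoms: none
Why: The chloroenamine converts the acid into acid chloride 18 under neutral conditions (the only by-product is an amide), and SnCl4 then ionises the C–Cl bond to an acylium ion or its tight ion pair. The acylium carbon is attacked by the ring A carbon ortho to the ether oxygen, which is also ortho to one methoxy group and para to the other, and proton loss from the arenium ion gives the aryl ketone; this is the classical intramolecular Friedel–Crafts acylation of 3-aryloxypropanoic acids to chroman-4-ones. Ring C closes in a six-membered mode, exo with respect to the acylium C–O multiple bond (6-exo-dig), since the tether O1–C2–C3–C4 allows no other ring size. No stereocentre is created; C3, set in step 7, should survive because no base is present to form a ketene from the α-aryl acyl chloride and the low temperature disfavours enolisation of the tin-bound ketone. Regioselectivity needs no control, as the two ortho carbons of the 3,5-dimethoxyphenoxy ring are equivalent and the carbon between the methoxy groups cannot reach the acylium ion. Chemoselectivity over ring B and the chromene alkene rests on intramolecularity, high dilution, the high nucleophilicity of the trioxygenated ring and a cold bicarbonate quench that removes HCl before warming.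

Step 12
Reactants: 19 (3S)-5,7-dimethoxy-3-(7-methoxy-2,2-dimethyl-2H-chromen-6-yl)chroman-4-one
Product: 21 (3S)-5-hydroxy-7-methoxy-3-(7-methoxy-2,2-dimethyl-2H-chromen-6-yl)chroman-4-one (CNP0310096.1), via (3S)-5-(dichloroboryloxy)-7-methoxy-3-(7-methoxy-2,2-dimethyl-2H-chromen-6-yl)chroman-4-one 20 (not isolated)
Conditions: BCl3, CH2Cl2, −78 to 0 °C; then aq. NaHCO3
Reagents that add atoms: none
Why: Chelation-directed Lewis acid ether cleavage: BCl3 binds the C4 carbonyl and the peri 5-methoxy oxygen in a six-membered chelate and chloride removes only that methyl group, the 7-methoxy group and the methoxy group on ring B lacking such assistance, while the low temperature should protect C3 and the chromene.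

**Compound list**

1 | resorcinol | Oc1cccc(O)c1 | starting material
2 | 3-methylbut-2-enoic acid | CC(C)=CC(=O)O | starting material
3 | 1-(2,4-dihydroxyphenyl)-3-methylbut-2-en-1-one | CC(C)=CC(=O)c1ccc(O)cc1O | intermediate
4 | 7-hydroxy-2,2-dimethylchroman-4-one | CC1(C)CC(=O)c2ccc(O)cc2O1 | intermediate
5 | 7-methoxy-2,2-dimethylchroman-4-one | COc1ccc2c(c1)OC(C)(C)CC2=O | intermediate
6 | 6-bromo-7-methoxy-2,2-dimethylchroman-4-one | COc1cc2c(cc1Br)C(=O)CC(C)(C)O2 | intermediate
7 | 6-bromo-7-methoxy-2,2-dimethylchroman-4-ol (racemic) | COc1cc2c(cc1Br)C(O)CC(C)(C)O2 | intermediate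
8 | 6-bromo-7-methoxy-2,2-dimethyl-2H-chromene | COc1cc2c(cc1Br)C=CC(C)(C)O2 | intermediate
9 | diethyl malonate | CCOC(=O)CC(=O)OCC | starting material
10 | diethyl 2-(7-methoxy-2,2-dimethyl-2H-chromen-6-yl)malonate | CCOC(=O)C(C(=O)OCC)c1cc2c(cc1OC)OC(C)(C)C=C2 | intermediate
11 | 2-(7-methoxy-2,2-dimethyl-2H-chromen-6-yl)propane-1,3-diol | OCC(CO)c1cc2c(cc1OC)OC(C)(C)C=C2 | intermediate
12 | (2S)-3-hydroxy-2-(7-methoxy-2,2-dimethyl-2H-chromen-6-yl)propyl acetate | OC[C@H](c1cc2c(cc1OC)OC(C)(C)C=C2)COC(C)=O | intermediate
13 | 3,5-dimethoxyphenol | COc1cc(O)cc(OC)c1 | starting material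
14 | (2S)-3-(3,5-dimethoxyphenoxy)-2-(7-methoxy-2,2-dimethyl-2H-chromen-6-yl)propyl acetate | COc1cc(OC)cc(OC[C@H](c2cc3c(cc2OC)OC(C)(C)C=C3)COC(C)=O)c1 | intermediate
15 | (2R)-3-(3,5-dimethoxyphenoxy)-2-(7-methoxy-2,2-dimethyl-2H-chromen-6-yl)propan-1-ol | COc1cc(OC)cc(OC[C@H](c2cc3c(cc2OC)OC(C)(C)C=C3)CO)c1 | intermediate
16 | (2S)-3-(3,5-dimethoxyphenoxy)-2-(7-methoxy-2,2-dimethyl-2H-chromen-6-yl)propanal | COc1cc(OC)cc(OC[C@H](c2cc3c(cc2OC)OC(C)(C)C=C3)C=O)c1 | intermediate
17 | (2S)-3-(3,5-dimethoxyphenoxy)-2-(7-methoxy-2,2-dimethyl-2H-chromen-6-yl)propanoic acid | COc1cc(OC)cc(OC[C@H](c2cc3c(cc2OC)OC(C)(C)C=C3)C(=O)O)c1 | intermediate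
18 | (2S)-3-(3,5-dimethoxyphenoxy)-2-(7-methoxy-2,2-dimethyl-2H-chromen-6-yl)propanoyl chloride | COc1cc(OC)cc(OC[C@H](c2cc3c(cc2OC)OC(C)(C)C=C3)C(=O)Cl)c1 | intermediate
19 | (3S)-5,7-dimethoxy-3-(7-methoxy-2,2-dimethyl-2H-chromen-6-yl)chroman-4-one | COc1cc(OC)c2c(c1)OC[C@H](c1cc3c(cc1OC)OC(C)(C)C=C3)C2=O | intermediate
20 | (3S)-5-(dichloroboryloxy)-7-methoxy-3-(7-methoxy-2,2-dimethyl-2H-chromen-6-yl)chroman-4-one | COc1cc(OB(Cl)Cl)c2c(c1)OC[C@H](c1cc3c(cc1OC)OC(C)(C)C=C3)C2=O | intermediate
21 | (3S)-5-hydroxy-7-methoxy-3-(7-methoxy-2,2-dimethyl-2H-chromen-6-yl)chroman-4-one | COc1cc(O)c2c(c1)OC[C@H](c1cc3c(cc1OC)OC(C)(C)C=C3)C2=O | target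

Total step count: 12
Longest linear sequence: 12 steps (from resorcinol 1 to target 21)

**Steps most likely to fail**

Step 11 (key step). What may go wrong:
- protonation or hydrochlorination of the chromene double bond and cationic oligomerisation under the Lewis acid;
- loss of carbon monoxide from the acylium ion to a benzylic cation stabilised by two oxygen substituents;
- erosion of C3 through enolisation of the tin-bound ketone.

The fallback no longer asks the ring closure to carry the stereocentre. It sets out from acid 17 and comes back at 19. Trifluoroacetic anhydride in CH2Cl2 at 0 °C should convert 17 into the mixed anhydride 3-(3,5-dimethoxyphenoxy)-2-(7-methoxy-2,2-dimethyl-2H-chromen-6-yl)propanoic trifluoroacetic anhydride F1. This should acylate ring A without tin or chloride, and the product is taken on as the racemate, rac-5,7-dimethoxy-3-(7-methoxy-2,2-dimethyl-2H-chromen-6-yl)chroman-4-one F2. C3 is then set by catalyst control in an asymmetric transfer hydrogenation with dynamic kinetic resolution (RuCl(p-cymene)[(S,S)-TsDPEN], HCO2H/Et3N, 40 °C). The amine equilibrates C3 while the catalyst reduces one enantiomer faster, and by analogy with aryl alkyl ketones the (S,S)-ligand should give the 4S carbinol. The expected product is the cis alcohol (3S,4S)-5,7-dimethoxy-3-(7-methoxy-2,2-dimethyl-2H-chromen-6-yl)chroman-4-ol F3. Oxidation with Dess–Martin periodinane and NaHCO3 in CH2Cl2 at 0 °C should return ketone 19.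

Step 7. What may go wrong: weak or reversed discrimination between the enantiotopic arms caused by the ortho-methoxy aryl group, and over-acylation to the diacetate.

The fallback uses the hydrolytic mode of the enzyme together with an exchange of protecting groups. It sets out from diol 11 and comes back at 15.
- Ac2O and pyridine should give the diacetate 2-(7-methoxy-2,2-dimethyl-2H-chromen-6-yl)propane-1,3-diyl diacetate F4.
- The same lipase in NaH2PO4/Na2HPO4 buffer at pH 7 should hydrolyse the arm it would otherwise acylate, leaving the antipodal monoacetate (2R)-3-hydroxy-2-(7-methoxy-2,2-dimethyl-2H-chromen-6-yl)propyl acetate F5.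
- Silylation (TBSCl, imidazole, CH2Cl2) should give (2S)-3-[(tert-butyldimethylsilyl)oxy]-2-(7-methoxy-2,2-dimethyl-2H-chromen-6-yl)propyl acetate F6.
- Methanolysis (K2CO3, MeOH) should free the other arm as (2S)-3-[(tert-butyldimethylsilyl)oxy]-2-(7-methoxy-2,2-dimethyl-2H-chromen-6-yl)propan-1-ol F7.
- Mitsunobu reaction with 13 (PPh3, DIAD, THF) should give tert-butyl{[(2S)-3-(3,5-dimethoxyphenoxy)-2-(7-methoxy-2,2-dimethyl-2H-chromen-6-yl)propyl]oxy}dimethylsilane F8.
- TBAF in THF should release alcohol 15.

Whichever monoacetate enantiomer the better enzymatic mode provides, either the direct sequence or this interchanged one leads to 15.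

Step 10. What may go wrong: enolisation of the transient aldehyde 16, which would erode C3 or expel the aryloxide by β-elimination.

The fallback accepts some erosion and restores optical purity by classical resolution. It sets out from acid 17 of reduced enantiomeric purity and comes back at 17. The acid is crystallised from ethanol or ethyl acetate as its salt with a single enantiomer of 1-phenylethylamine, the enantiomer giving the less soluble salt with the (S)-acid being chosen by trial. This gives 1-phenylethylammonium (2S)-3-(3,5-dimethoxyphenoxy)-2-(7-methoxy-2,2-dimethyl-2H-chromen-6-yl)propanoate F9. Dilute aqueous HCl and extraction should return 17.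

**Further compounds**

F1 | step 11 | 3-(3,5-dimethoxyphenoxy)-2-(7-methoxy-2,2-dimethyl-2H-chromen-6-yl)propanoic trifluoroacetic anhydride | COc1cc(OC)cc(OC[C@H](c2cc3c(cc2OC)OC(C)(C)C=C3)C(=O)OC(=O)C(F)(F)F)c1
F2 | step 11 | rac-5,7-dimethoxy-3-(7-methoxy-2,2-dimethyl-2H-chromen-6-yl)chroman-4-one | COc1cc(OC)c2c(c1)OCC(c1cc3c(cc1OC)OC(C)(C)C=C3)C2=O
F3 | step 11 | (3S,4S)-5,7-dimethoxy-3-(7-methoxy-2,2-dimethyl-2H-chromen-6-yl)chroman-4-ol | COc1cc(OC)c2c(c1)OC[C@H](c1cc3c(cc1OC)OC(C)(C)C=C3)[C@@H]2O
F4 | step 7 | 2-(7-methoxy-2,2-dimethyl-2H-chromen-6-yl)propane-1,3-diyl diacetate | CC(=O)OCC(COC(C)=O)c1cc2c(cc1OC)OC(C)(C)C=C2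
F5 | step 7 | (2R)-3-hydroxy-2-(7-methoxy-2,2-dimethyl-2H-chromen-6-yl)propyl acetate | CC(=O)OC[C@H](c1cc2c(cc1OC)OC(C)(C)C=C2)CO
F6 | step 7 | (2S)-3-[(tert-butyldimethylsilyl)oxy]-2-(7-methoxy-2,2-dimethyl-2H-chromen-6-yl)propyl acetate | CC(=O)OC[C@H](c1cc2c(cc1OC)OC(C)(C)C=C2)CO[Si](C)(C)C(C)(C)C
F7 | step 7 | (2S)-3-[(tert-butyldimethylsilyl)oxy]-2-(7-methoxy-2,2-dimethyl-2H-chromen-6-yl)propan-1-ol | OC[C@H](c1cc2c(cc1OC)OC(C)(C)C=C2)CO[Si](C)(C)C(C)(C)C
F8 | step 7 | tert-butyl{[(2S)-3-(3,5-dimethoxyphenoxy)-2-(7-methoxy-2,2-dimethyl-2H-chromen-6-yl)propyl]oxy}dimethylsilane | COc1cc(OC)cc(OC[C@H](c2cc3c(cc2OC)OC(C)(C)C=C3)CO[Si](C)(C)C(C)(C)C)c1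
F9 | step 10 | 1-phenylethylammonium (2S)-3-(3,5-dimethoxyphenoxy)-2-(7-methoxy-2,2-dimethyl-2H-chromen-6-yl)propanoate (amine stereochemistry not shown) | COc1cc(OC)cc(OC[C@H](c2cc3c(cc2OC)OC(C)(C)C=C3)C(=O)[O-])c1.CC([NH3+])c1ccccc1
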